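## Retrosynthetic overview

1. The ring acetate, the free phenol and the angelate are late functional-group operations: hydroquinone monoacetate ⇐ quinone ⇐ p-methoxyphenol; the C=CH2 group ⇐ aryl ketone by methylenation.
2. Key bond, aryl–C(=O): photochemical 1,3-acyl shift (photo-Fries) of the aryl ester of the α-hydroxy acid. The para-OMe blocks the para position, so only the required ortho carbon can take the acyl group.
3. CH2–CH=CMe2 bond: Ni-electrocatalytic decarboxylative alkenylation of the β-carboxyl of a malate with 1-bromo-2-methylpropene.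
4. The only stereocentre is bought as L-malic acid (S) and is never a reacting centre. The phenol first protects C1 as its aryl ester and then becomes the arene of the target.
5. No ring is formed; the benzene ring is bought as 2,4-dimethoxy-3-methylbenzaldehyde and converted to the phenol by Dakin oxidation.

Assumption: the target is taken exactly as drawn, (S) at the carbinol carbon with a (Z)-2-methylbut-2-enoate (angelate); 1, 4, 8 and angelic anhydride are treated as catalogue chemicals.

## Route

Step 1
Reactants: 1 2,4-dimethoxy-3-methylbenzaldehyde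
Product: 3 2,4-dimethoxy-3-methylphenol, via aryl formate 2 (not isolated)
Conditions: mCPBA, CH2Cl2, rt; Na2S2O3/NaHCO3 wash; then K2CO3 (cat.), MeOH, rt
Reagents that add atoms: meta-chloroperbenzoic acid, O=C(OO)c1cccc(Cl)c1
Why: Dakin-type Baeyer–Villiger oxidation in which the electron-rich 2,4-dialkoxyaryl group migrates to give the formate, which is methanolysed to the phenol; no stereocentre is involved.

Step 2
Reactants: 4 L-malic acid; 3 2,4-dimethoxy-3-methylphenol
Product: 7 (3S)-4-(2,4-dimethoxy-3-methylphenoxy)-3-hydroxy-4-oxobutanoic acid, via O-trifluoroacetylmalic anhydride 5 (not isolated), via aryl trifluoroacetoxysuccinate 6 (not isolated)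
Conditions: TFAA, 0 °C → rt, then evaporate; 3, toluene, 50 °C (no base); MeOH, rt
Reagents that add atoms: trifluoroacetic anhydride, O=C(OC(=O)C(F)(F)F)C(F)(F)F (its CF3CO group is carried only by 5 and 6 and is lost before 7)
Why: Regioselective ring opening of an O-acyl malic anhydride (the known malic acid 1-monoester synthesis, here with a phenol): the phenol attacks the more electrophilic carbonyl next to the acyloxy-bearing carbon, base is avoided because amines eliminate CF3CO2H to maleic anhydride, and methanolysis removes the trifluoroacetate; C2 of L-malic acid undergoes no bond change, so (S) is kept.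

Step 3
Reactants: 7 (3S)-4-(2,4-dimethoxy-3-methylphenoxy)-3-hydroxy-4-oxobutanoic acid; 8 1-bromo-2-methylprop-1-ene
Product: 10 2,4-dimethoxy-3-methylphenyl (2S)-2-hydroxy-5-methylhex-4-enoate, via NHPI ester 9 (not isolated)
Conditions: NHPI, DIC, THF, rt (filter urea); then NiCl2·6H2O (10 mol%), 2,2'-bipyridine (10 mol%), AgNO3 (0.3 equiv), 8 (3 equiv), DMF, Mg(+)/RVC(−), constant current (about 2.5 F/mol), rt
Reagents that add atoms: N-hydroxyphthalimide, O=C1c2ccccc2C(=O)N1O (carried only by 9)
Why: Ni-electrocatalytic decarboxylative alkenylation of a redox-active ester (reductive cross-electrophile coupling): low-valent Ni fragments the NHPI ester to CO2 and a primary radical at C3, which is captured by the alkenyl–Ni species from 8 and reductively eliminated to the prenyl C–C bond; the radical is one carbon away from the stereocentre, so (S) is retained.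

Step 4
Reactants: 10 2,4-dimethoxy-3-methylphenyl (2S)-2-hydroxy-5-methylhex-4-enoate
Product: 11 (2S)-2-hydroxy-1-(2-hydroxy-3,5-dimethoxy-4-methylphenyl)-5-methylhex-4-en-1-one
Conditions: hν (254 nm, FEP flow coil), degassed MeCN (0.01 M), rt, to about 80% conversion (recover 10)
Reagents that add atoms: none
Why: Proposed new method: photo-Fries 1,3-shift of an unprotected, stereogenic α-hydroxyacyl group — excitation of the aryl ester gives O–C(O) homolysis to a caged aryloxyl/acyl radical pair that recombines at C6, the only free ortho carbon (para and the other ortho position carry OMe), and tautomerises to the o-hydroxyaryl ketone, which is protected from further photolysis by excited-state intramolecular proton transfer; geminate recombination should outrun decarbonylation of the α-hydroxyacyl radical, and the σ-acyl radical never involves C2, so (S) is kept; the closest known reaction is the photo-Fries rearrangement of simple aryl alkanoates such as 4-methoxyphenyl acetate to 2-hydroxy-5-methoxyacetophenone.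

Step 5
Reactants: 11 (2S)-2-hydroxy-1-(2-hydroxy-3,5-dimethoxy-4-methylphenyl)-5-methylhex-4-en-1-one
Product: 12 6-[(3S)-3-hydroxy-6-methylhepta-1,5-dien-2-yl]-2,4-dimethoxy-3-methylphenol
Conditions: Zn, CH2Br2, TiCl4, THF (pre-formed reagent, about 5 equiv); 11 in CH2Cl2, 0 °C → rt; NaHCO3 work-up
Reagents that add atoms: dibromomethane, BrCBr
Why: Takai–Lombardo methylenation: the non-basic CH2(ZnBr)2/TiCl4 reagent converts the aryl ketone into the 1,1-disubstituted alkene without enolising the α-hydroxy ketone (stereocentre kept) and tolerates the two free OH groups when used in excess.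

Step 6
Reactants: 12 6-[(3S)-3-hydroxy-6-methylhepta-1,5-dien-2-yl]-2,4-dimethoxy-3-methylphenol
Product: 13 (3S)-2-(2-hydroxy-3,5-dimethoxy-4-methylphenyl)-6-methylhepta-1,5-dien-3-yl (2Z)-2-methylbut-2-enoate
Conditions: LiHMDS (2.1 equiv), THF, −78 °C; angelic anhydride (1.05 equiv), −78 → −20 °C; NH4Cl
Reagents that add atoms: angelic anhydride [(2Z)-2-methylbut-2-enoic anhydride], C/C=C(/C)C(=O)OC(=O)/C(C)=C\C
Why: Low-temperature alkoxide acylation with angelic anhydride (avoids Z→E isomerisation to the tiglate): the secondary lithium alkoxide is far more nucleophilic than the hindered phenoxide, and any aryl angelate formed would pass its acyl group on to the alkoxide, so the alkyl angelate with free phenol results; O-acylation leaves C3 untouched (S).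

Step 7
Reactants: 13 (3S)-2-(2-hydroxy-3,5-dimethoxy-4-methylphenyl)-6-methylhepta-1,5-dien-3-yl (2Z)-2-methylbut-2-enoate
Product: 14 (3S)-2-(5-methoxy-4-methyl-3,6-dioxocyclohexa-1,4-dien-1-yl)-6-methylhepta-1,5-dien-3-yl (2Z)-2-methylbut-2-enoate
Conditions: PhI(OAc)2 (1.1 equiv), MeCN/H2O 4:1, 0 °C, 15 min
Reagents that add atoms: water, O
Why: Oxidative demethylation of a 4-methoxyphenol with a hypervalent iodine reagent: water adds para to the phenoxonium ion at the OMe-bearing carbon and methanol is lost to give the p-quinone (as in coenzyme Q0 syntheses from 4-methoxyphenols), while the alkenes and the allylic angelate are inert.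

Step 8
Reactants: 14 (3S)-2-(5-methoxy-4-methyl-3,6-dioxocyclohexa-1,4-dien-1-yl)-6-methylhepta-1,5-dien-3-yl (2Z)-2-methylbut-2-enoate
Product: 16 (3S)-2-(5-acetoxy-2-hydroxy-3-methoxy-4-methylphenyl)-6-methylhepta-1,5-dien-3-yl (2Z)-2-methylbut-2-enoate, via hydroquinone 15 (not isolated)
Conditions: Na2S2O4, EtOAc/H2O, rt; then Ac2O (1.05 equiv), pyridine, CH2Cl2, −20 °C, Ar
Reagents that add atoms: acetic anhydride, CC(=O)OC(C)=O
Why: Dithionite reduction of the quinone followed by sterically controlled monoacetylation: the OH flanked by CH3 and H is acetylated, while the OH flanked by OMe and the branched side chain (and hydrogen-bonded to OMe) stays free; no stereocentre is touched and the product is the target.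

## Compound list

1 | 2,4-dimethoxy-3-methylbenzaldehyde | O=Cc1ccc(OC)c(C)c1OC | starting material
2 | 2,4-dimethoxy-3-methylphenyl formate | O=COc1ccc(OC)c(C)c1OC | intermediate
3 | 2,4-dimethoxy-3-methylphenol | Oc1ccc(OC)c(C)c1OC | intermediate
4 | L-malic acid, (2S)-2-hydroxybutanedioic acid | O[C@@H](CC(=O)O)C(=O)O | starting material
5 | (3S)-2,5-dioxooxolan-3-yl trifluoroacetate (O-trifluoroacetyl-L-malic anhydride) | O=C1C[C@H](OC(=O)C(F)(F)F)C(=O)O1 | intermediate
6 | (3S)-4-(2,4-dimethoxy-3-methylphenoxy)-4-oxo-3-(trifluoroacetoxy)butanoic acid | OC(=O)C[C@H](OC(=O)C(F)(F)F)C(=O)Oc1ccc(OC)c(C)c1OC | intermediate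
7 | (3S)-4-(2,4-dimethoxy-3-methylphenoxy)-3-hydroxy-4-oxobutanoic acid | OC(=O)C[C@H](O)C(=O)Oc1ccc(OC)c(C)c1OC | intermediate
8 | 1-bromo-2-methylprop-1-ene | CC(C)=CBr | starting material
9 | 1-(2,4-dimethoxy-3-methylphenyl) 4-(1,3-dioxoisoindolin-2-yl) (2S)-2-hydroxybutanedioate | O=C(C[C@H](O)C(=O)Oc1ccc(OC)c(C)c1OC)ON1C(=O)c2ccccc2C1=O | intermediate
10 | 2,4-dimethoxy-3-methylphenyl (2S)-2-hydroxy-5-methylhex-4-enoate | CC(C)=CC[C@H](O)C(=O)Oc1ccc(OC)c(C)c1OC | intermediate
11 | (2S)-2-hydroxy-1-(2-hydroxy-3,5-dimethoxy-4-methylphenyl)-5-methylhex-4-en-1-one | CC(C)=CC[C@H](O)C(=O)c1cc(OC)c(C)c(OC)c1O | intermediate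
12 | 6-[(3S)-3-hydroxy-6-methylhepta-1,5-dien-2-yl]-2,4-dimethoxy-3-methylphenol | C=C(c1cc(OC)c(C)c(OC)c1O)[C@@H](O)CC=C(C)C | intermediate
13 | (3S)-2-(2-hydroxy-3,5-dimethoxy-4-methylphenyl)-6-methylhepta-1,5-dien-3-yl (2Z)-2-methylbut-2-enoate | C=C(c1cc(OC)c(C)c(OC)c1O)[C@H](CC=C(C)C)OC(=O)/C(C)=C\C | intermediate
14 | (3S)-2-(5-methoxy-4-methyl-3,6-dioxocyclohexa-1,4-dien-1-yl)-6-methylhepta-1,5-dien-3-yl (2Z)-2-methylbut-2-enoate | C=C(C1=CC(=O)C(C)=C(OC)C1=O)[C@H](CC=C(C)C)OC(=O)/C(C)=C\C | intermediate
15 | (3S)-2-(2,5-dihydroxy-3-methoxy-4-methylphenyl)-6-methylhepta-1,5-dien-3-yl (2Z)-2-methylbut-2-enoate | C=C(c1cc(O)c(C)c(OC)c1O)[C@H](CC=C(C)C)OC(=O)/C(C)=C\C | intermediate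
16 | (3S)-2-(5-acetoxy-2-hydroxy-3-methoxy-4-methylphenyl)-6-methylhepta-1,5-dien-3-yl (2Z)-2-methylbut-2-enoate (CNP0305991.1) | C=C(c1cc(OC(C)=O)c(C)c(OC)c1O)[C@H](CC=C(C)C)OC(=O)/C(C)=C\C | target

## Step count and risks

Total steps: 8. Longest linear sequence: 8 (1 → 16; 7 steps from L-malic acid 4).

The three steps most likely to fail:

Step 4 (the proposed photo-Fries shift). Possible failures are cage escape with decarbonylation of the α-hydroxyacyl radical, or low quantum yield. The fallback uses known chemistry, sets out from 3 and 10 and returns at 11. Phenol 3 is brominated ortho to OH (NBS, cat. i-Pr2NH, CH2Cl2, 0 °C) to 6-bromo-2,4-dimethoxy-3-methylphenol F5. Ester 10 is converted with MeNH(OMe)·HCl/i-PrMgCl (THF, −20 °C) into the Weinreb amide (2S)-2-hydroxy-N-methoxy-N,5-dimethylhex-4-enamide F6, which releases 3 for recycling. F5 with 2 equiv n-BuLi (−78 °C) gives the C,O-dilithiated phenoxide, which adds to the magnesium alkoxide of F6 and gives 11 after NH4Cl (Weinreb ketone synthesis).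

Step 3 (electrolysis on an aryl hemimalate). The substrate can expel the phenol through its own carboxylate and carries a free β-OH next to the radical site. The fallback moves the C–C coupling onto an acetonide and so also bypasses step 2; it sets out from 4 (with 8 and 3 as partners) and returns at 10. Acid 4 with 2,2-dimethoxypropane/PPTS gives (4S)-2,2-dimethyl-5-oxo-1,3-dioxolane-4-acetic acid F1. Its NHPI ester 1,3-dioxoisoindolin-2-yl 2-[(4S)-2,2-dimethyl-5-oxo-1,3-dioxolan-4-yl]acetate F2 has no aryl ester and no free OH. F2 is coupled with 8 under the same Ni electrolysis to (5S)-2,2-dimethyl-5-(3-methylbut-2-en-1-yl)-1,3-dioxolan-4-one F3. LiOH, then citric acid, gives (2S)-2-hydroxy-5-methylhex-4-enoic acid F4, and Steglich esterification with 3 (DCC, cat. DMAP, CH2Cl2) gives 10.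

Step 5 (methylenation of a chelated o-hydroxyaryl α-hydroxy ketone). The carbonyl may be sluggish, and the Lewis-acidic medium could close the α-OH onto the prenyl alkene. The fallback is a Peterson olefination under basic conditions; it sets out from 11 and returns at 12. Excess Me3SiCH2Li/CeCl3 (THF, −78 °C) adds to the ketone to give (3S)-2-(2-hydroxy-3,5-dimethoxy-4-methylphenyl)-6-methyl-1-(trimethylsilyl)hept-5-ene-2,3-diol F7 as a mixture of C2 epimers. KOt-Bu (THF, 0 °C → rt) then eliminates it to 12; the stereocentre is no longer α to a carbonyl, so base is harmless.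

## Further compounds

F1 | step 3 | (4S)-2,2-dimethyl-5-oxo-1,3-dioxolane-4-acetic acid | CC1(C)O[C@@H](CC(=O)O)C(=O)O1
F2 | step 3 | 1,3-dioxoisoindolin-2-yl 2-[(4S)-2,2-dimethyl-5-oxo-1,3-dioxolan-4-yl]acetate | CC1(C)O[C@@H](CC(=O)ON2C(=O)c3ccccc3C2=O)C(=O)O1
F3 | step 3 | (5S)-2,2-dimethyl-5-(3-methylbut-2-en-1-yl)-1,3-dioxolan-4-one | CC1(C)O[C@@H](CC=C(C)C)C(=O)O1
F4 | step 3 | (2S)-2-hydroxy-5-methylhex-4-enoic acid | CC(C)=CC[C@H](O)C(=O)O
F5 | step 4 | 6-bromo-2,4-dimethoxy-3-methylphenol | Oc1c(Br)cc(OC)c(C)c1OC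
F6 | step 4 | (2S)-2-hydroxy-N-methoxy-N,5-dimethylhex-4-enamide | CC(C)=CC[C@H](O)C(=O)N(C)OC
F7 | step 5 | (3S)-2-(2-hydroxy-3,5-dimethoxy-4-methylphenyl)-6-methyl-1-(trimethylsilyl)hept-5-ene-2,3-diol | C[Si](C)(C)CC(O)(c1cc(OC)c(C)c(OC)c1O)[C@@H](O)CC=C(C)C
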